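The step that joins first end groups and second end groups into links and frees the released group cannot outrun its forward rate, and it cannot pass its balance while released group stays in the flask. The scavenger removes that group.

| setting | Tuesday's | Monday's | theta | gamma |
|---|---|---|---|---|
| first end groups | 0.19 M | 0.19 M | 0.19 M | 0.19 M |
| second end groups | 0.186 M | 0.186 M | 0.186 M | 0.186 M |
| scavenger | 0.052 M | 0.13 M | 0.0950 M | 0.190 M |
| remark | run made earlier | run made earlier |  |  |
| time |  |  | 3.0 min | 3.0 min |

| run | time / s | first end groups / % | links / % |
|---|---|---|---|
| Tuesday's | 10.0 | 71.5 | 25.3 |
| Tuesday's | 25.0 | 53.5 | 43.7 |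
| Tuesday's | 40.0 | 42.0 | 51.9 |
| Tuesday's | 60.0 | 35.6 | 59.1 |
| Tuesday's | 90.0 | 30.9 | 61.5 |
| Tuesday's | 120 | 30.9 | 63.4 |
| Monday's | 10.0 | 74.4 | 25.2 |
| Monday's | 15.0 | 65.4 | 32.0 |
| Monday's | 30.0 | 50.1 | 47.1 |
| Monday's | 50.0 | 40.7 | 60.2 |
| Monday's | 80.0 | 29.1 | 70.8 |
| Monday's | 120 | 22.4 | 76.1 |

(readings scatter by 1 percentage point)

* part of the first end groups that has reacted at the end, theta
* part of the first end groups that has reacted at the end, gamma
* what raising the concentration of scavenger from its lowest to its highest value here does to the part of the first end groups that has reacted (changes below 5 percentage points count as none) (it rises / no change / it falls)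

- what is said of released group includes idle adduct
- steps that have been proposed: scavenger + released group -> scavenged by-product; first end groups + released group <-> idle adduct; first end groups + second end groups <-> links + released group
- what has gone from first end groups into another species counts as reacted, even if it can come back

So I hold two amounts against each other. Monday's run at 30.0 s has 0.0895 M of links, less than its 0.13 M of scavenger, so that reading shows the forward step, and second-order decay gives:

k = 0.175 /M/s

demand in 3.0 min = 0.161 M

theta: 0.0950 M / 0.161 M = 0.591

gamma: 0.190 M / 0.161 M = 1.18

Demand is the released group the forward step alone frees in that time; scavenger charged over demand is the cover. Gamma's cover exceeds one, so I reckon gamma at the demand, 84.6 % reacted: kinetic control. Theta's falls short, its 0.0950 M of scavenger being less than the demand, so I reckon theta at its balance: thermodynamic control. I read that balance, with its scatter, from Tuesday's last reading, first end groups at 30.9 %, with reacted first end groups counted as links: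

reacted × (reacted − scavenger) / (first left × second left) = 3.24

On theta's charges this gives 0.142 M, or 74.9 % reacted, so I expect a rise of 9.7 percentage points, more than 5 points.

The forecast says 74 % and 84 %, each below my figure, and it rises, holding of gamma that “scavenger is never exhausted”.

The flask gives 74.1 % for theta and 84.2 % for gamma: it rises, by 10 points.

    scavenger + released group → scavenged by-product (k = 4.20 /M/s)
    first end groups + released group ⇌ idle adduct, settled at all times (K = 3.30 /M)
    first end groups + second end groups ⇌ links + released group (K = 1.90, k = 0.180 /M/s)

Theta, cover 0.591, ends with 0 % of its scavenger free; gamma, cover 1.18, ends with 16.4 %. With second end groups cut to 0.11 M, theta's neighbour has a demand of 0.106 M and a cover of 0.896, just under one, and it ends at 55.2 % reacted with 0.95 % of its scavenger free.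

Readings and results were generated by integration with made-up constants; the scatter is artificial.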